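**Retrosynthetic overview** (isochromanone numbering: C1 lactone carbonyl, O2, C3, C4, C4a–C8a; side chain C1', C2' … counted from C3)

1. Target ⇐ its 6,8-dimethoxy lactone, by chelation-controlled cleavage of the 8-methyl ether only (last step).
2. The dimethoxy lactone ⇐ three components joined at C3 in one operation: the benzylic carbanion of methyl 2,4-dimethoxy-6-methylbenzoate (benzene ring, C1, C4), vinylboronic acid pinacol ester (C3 and C1'; boron is the latent ring oxygen) and 10-iododecan-5-one (C2' to the chain end). A nickel-catalysed enantioselective conjunctive cross-coupling makes C4–C3 and C1'–C2'; oxidation and lactonisation follow in the same flask.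
3. Enabling feature: C3 is a secondary oxygen-bearing carbon between two CH2 groups, benzylic C4 and side-chain C1'. C4 sits on the benzene ring ortho to the carboxyl carbon C1, which acidifies it for lateral lithiation and later captures the C3 oxygen. C3–C1' therefore maps onto a vinylboron unit, and the chain ketone at C7' is remote and needs no protection.
4. 10-Iododecan-5-one ⇐ 6-bromohexanoyl chloride and n-butylmagnesium chloride (iron-catalysed acylation), then halide exchange.
5. Ring order: the benzene ring is purchased; the only ring formed is the δ-lactone (pyranone) ring, closed in the key step.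

Key step: step 3

Assumption: the sense of induction of the nickel/PyBox catalyst with a benzylic migrating group is not established, so the ligand enantiomer that delivers the (R)-boronate is to be used.

**Route**

Step 1
Reactants: 1 6-bromohexanoyl chloride; 2 n-butylmagnesium chloride
Product: 3 10-bromodecan-5-one
Conditions: Fe(acac)3 (3 mol %), THF, −78 °C, slow addition of 2 (1.05 equiv)
Reagents that add atoms: none
Why: Iron-catalysed acylation of a Grignard reagent by an acid chloride is much faster at −78 °C than addition to the ketone formed or attack at the primary C–Br bond, so the bromo ketone should form cleanly.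

Step 2
Reactants: 3 10-bromodecan-5-one
Product: 4 10-iododecan-5-one
Conditions: NaI (3 equiv), acetone, reflux
Reagents that add atoms: sodium iodide, [Na+].[I-]
Why: Finkelstein halide exchange (SN2 at an unhindered primary carbon) is driven by precipitation of NaBr from acetone and leaves the ketone untouched.

Step 3
Reactants: 5 methyl 2,4-dimethoxy-6-methylbenzoate; 6 vinylboronic acid pinacol ester (4,4,5,5-tetramethyl-2-vinyl-1,3,2-dioxaborolane); 4 10-iododecan-5-one
Product: 11 (3R)-6,8-dimethoxy-3-(7-oxoundecyl)-3,4-dihydro-1H-isochromen-1-one, via benzylic lithium species 7 (not isolated), via vinylboron ate complex 8 (not isolated), via secondary pinacol boronate 9 (not isolated), via hydroxy ester 10 (not isolated)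
Conditions: LDA (1.0 equiv), THF, −78 °C; 6, −78 → 0 °C; volatiles removed in vacuo; 4, NiBr2·glyme (10 mol %), Ph-PyBox (12 mol %, enantiomer chosen for the (R)-boronate), THF/DMSO, rt; then 3 M NaOH, 30% H2O2, 0 °C → rt; then 1 M HCl, rt
Reagents that add atoms: hydrogen peroxide, OO
Why: Proposed new method: the C1 ester acidifies the ortho methyl group, so LDA gives the benzylic lithium species 7 (the carbanion known from lateral lithiation of o-toluates), which adds to boron of 6 to form ate complex 8; an alkyl–nickel species generated from iodide 4 (halogen abstraction, then radical capture by the chiral nickel complex) binds the vinyl group of 8 and induces an anti-periplanar 1,2-shift of the benzylic carbon from boron to the boron-bearing carbon (C4–C3 bond) while the terminal carbon C1' bonds to nickel, and C(sp3)–C(sp3) reductive elimination then forms the C1'–C2' bond of 9. The closest known reaction type is the nickel-catalysed enantioselective conjunctive cross-coupling of organolithium-derived vinylboron ate complexes with unactivated primary alkyl iodides; what is new is an ester-bearing benzylic carbanion as the migrating group and a keto iodide as the electrophile. The single stereocentre C3 is set in the metallate shift by the face of the vinyl group that the ligand-bound nickel selects (catalyst control) and is carried over with retention in the stereospecific boron-to-oxygen shift of the hydroperoxide adduct. The δ-lactone ring (the only ring closed) forms by 6-exo-trig attack of the C3 oxygen of 10 on the ester carbonyl C1 with loss of methanol, as it does spontaneously in aldehyde additions of the same carbanion, and the acid finish recloses any lactone opened by hydroxide. The step needs the conjunctive pathway to outrun direct transfer of the vinyl or benzyl group from boron to nickel and β-hydride elimination of the alkyl–nickel species, which the tridentate ligand and the DMSO co-solvent are meant to secure; the ketone of 4 and the ester stay untouched because no free organolithium remains once 8 has formed.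

Step 4
Reactants: 11 (3R)-6,8-dimethoxy-3-(7-oxoundecyl)-3,4-dihydro-1H-isochromen-1-one
Product: 12 (3R)-8-hydroxy-6-methoxy-3-(7-oxoundecyl)-3,4-dihydro-1H-isochromen-1-one
Conditions: BCl3 (1 M in CH2Cl2, 2.5 equiv), CH2Cl2, −78 → 0 °C; then H2O
Reagents that add atoms: none
Why: Chelation-controlled aryl methyl ether cleavage: boron binds between the lactone carbonyl oxygen and the peri 8-methoxy oxygen, so chloride removes only that methyl group (the standard selective demethylation of 6,8-dimethoxy-3,4-dihydroisocoumarins), and C3, not being α to a carbonyl group, cannot epimerise.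

**Compound list**

1 | 6-bromohexanoyl chloride | O=C(Cl)CCCCCBr | starting material
2 | n-butylmagnesium chloride | CCCC[Mg]Cl | starting material
3 | 10-bromodecan-5-one | CCCCC(=O)CCCCCBr | intermediate
4 | 10-iododecan-5-one | CCCCC(=O)CCCCCI | intermediate
5 | methyl 2,4-dimethoxy-6-methylbenzoate | COC(=O)c1c(C)cc(OC)cc1OC | starting material
6 | vinylboronic acid pinacol ester (4,4,5,5-tetramethyl-2-vinyl-1,3,2-dioxaborolane) | C=CB1OC(C)(C)C(C)(C)O1 | starting material
7 | methyl 2-(lithiomethyl)-4,6-dimethoxybenzoate (benzylic lithium species) | [Li]Cc1cc(OC)cc(OC)c1C(=O)OC | intermediate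
8 | lithium {[3,5-dimethoxy-2-(methoxycarbonyl)phenyl]methyl}(ethenyl)(pinacolato)borate (ate complex) | [Li+].C=C[B-]1(Cc2cc(OC)cc(OC)c2C(=O)OC)OC(C)(C)C(C)(C)O1 | intermediate
9 | methyl 2,4-dimethoxy-6-[(2R)-9-oxo-2-(4,4,5,5-tetramethyl-1,3,2-dioxaborolan-2-yl)tridecyl]benzoate | CCCCC(=O)CCCCCC[C@@H](B1OC(C)(C)C(C)(C)O1)Cc1cc(OC)cc(OC)c1C(=O)OC | intermediate
10 | methyl 2-[(2R)-2-hydroxy-9-oxotridecyl]-4,6-dimethoxybenzoate | CCCCC(=O)CCCCCC[C@@H](O)Cc1cc(OC)cc(OC)c1C(=O)OC | intermediate
11 | (3R)-6,8-dimethoxy-3-(7-oxoundecyl)-3,4-dihydro-1H-isochromen-1-one | CCCCC(=O)CCCCCC[C@@H]1Cc2cc(OC)cc(OC)c2C(=O)O1 | intermediate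
12 | (3R)-8-hydroxy-6-methoxy-3-(7-oxoundecyl)-3,4-dihydro-1H-isochromen-1-one | CCCCC(=O)CCCCCC[C@@H]1Cc2cc(OC)cc(O)c2C(=O)O1 | target

**Step count**

Total steps: 4. Longest linear sequence: 4 (steps 1, 2, 3, 4).

**Steps most likely to fail, with fallbacks**

Step 3 (bears the label). What may go wrong: the ate complex may transfer its vinyl or benzyl group directly to nickel instead of undergoing the metallate shift. It may also revert to the stabilised carbanion, which would then attack the ketone or an ester. Even if the coupling runs, facial selectivity in the shift may be poor with a benzylic migrating group.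
Fallback (known chemistry; sets out from bromo ketone 3 and returns at lactone 11; the C1'–C2' bond is then made by copper-catalysed Grignard opening of a terminal epoxide):
- 3 is ketalised (ethylene glycol, p-TsOH, toluene, Dean–Stark) to 2-(5-bromopentyl)-2-butyl-1,3-dioxolane F1, which is converted with Mg in THF into [5-(2-butyl-1,3-dioxolan-2-yl)pentyl]magnesium bromide F2.
- In parallel, purchased N,N-diethyl-2,4-dimethoxybenzamide is ortho-lithiated next to the amide (s-BuLi, TMEDA, THF, −78 °C) to [2-(diethylcarbamoyl)-3,5-dimethoxyphenyl]lithium F3.
- F3 opens purchased (S)-epichlorohydrin at the terminal epoxide carbon (BF3·OEt2, −78 °C) to give 2-[(2S)-3-chloro-2-hydroxypropyl]-N,N-diethyl-4,6-dimethoxybenzamide F4; the stereocentre is taken from the chiral pool and is not touched.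
- NaOH closes F4 to N,N-diethyl-2,4-dimethoxy-6-{[(2S)-oxiran-2-yl]methyl}benzamide F5.
- F2 opens F5 at the terminal carbon (CuI cat., THF, −30 °C) to give N,N-diethyl-2-[(2R)-8-(2-butyl-1,3-dioxolan-2-yl)-2-hydroxyoctyl]-4,6-dimethoxybenzamide F6.
- Warming F6 in aqueous HCl/dioxane lactonises the hydroxy amide and removes the dioxolane in one operation, giving 11.

Step 4. What may go wrong: loss of discrimination between the two methyl ethers (the 6-methoxy group is cleaved as well), or stalled conversion because the chain ketone sequesters the Lewis acid.
Fallback (sets out from 11 and returns at 12): both ethers are cleaved on purpose with BBr3 (CH2Cl2, −78 → 0 °C) to (3R)-6,8-dihydroxy-3-(7-oxoundecyl)-3,4-dihydro-1H-isochromen-1-one F7. The free, more acidic 6-hydroxyl is then methylated selectively (MeI 1.05 equiv, K2CO3, acetone, rt), since the 8-hydroxyl is tied up in a hydrogen bond to the lactone carbonyl; this should give 12.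

Step 1. What may go wrong: over-addition of the Grignard reagent to the newly formed ketone, or competing coupling at the C–Br terminus.
Fallback (sets out from 2 and returns at 4, bypassing 3 and step 2): 2 is added to purchased cyclohexanone (THF, 0 °C) to give 1-butylcyclohexan-1-ol F8. Its hypoiodite, formed in situ (PhI(OAc)2, I2, CH2Cl2, visible light, rt), should fragment through the alkoxy radical by β-scission of a ring C–C bond; the resulting primary radical takes up iodine to give 4 directly, with the ketone unmasked in the same event.

**Further compounds**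

F1 | step 3 | 2-(5-bromopentyl)-2-butyl-1,3-dioxolane | CCCCC1(CCCCCBr)OCCO1
F2 | step 3 | [5-(2-butyl-1,3-dioxolan-2-yl)pentyl]magnesium bromide | CCCCC1(CCCCC[Mg]Br)OCCO1
F3 | step 3 | [2-(diethylcarbamoyl)-3,5-dimethoxyphenyl]lithium | [Li]c1cc(OC)cc(OC)c1C(=O)N(CC)CC
F4 | step 3 | 2-[(2S)-3-chloro-2-hydroxypropyl]-N,N-diethyl-4,6-dimethoxybenzamide | CCN(CC)C(=O)c1c(OC)cc(OC)cc1C[C@H](O)CCl
F5 | step 3 | N,N-diethyl-2,4-dimethoxy-6-{[(2S)-oxiran-2-yl]methyl}benzamide | CCN(CC)C(=O)c1c(OC)cc(OC)cc1C[C@H]1CO1
F6 | step 3 | N,N-diethyl-2-[(2R)-8-(2-butyl-1,3-dioxolan-2-yl)-2-hydroxyoctyl]-4,6-dimethoxybenzamide | CCCCC1(CCCCCC[C@@H](O)Cc2cc(OC)cc(OC)c2C(=O)N(CC)CC)OCCO1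
F7 | step 4 | (3R)-6,8-dihydroxy-3-(7-oxoundecyl)-3,4-dihydro-1H-isochromen-1-one | CCCCC(=O)CCCCCC[C@@H]1Cc2cc(O)cc(O)c2C(=O)O1
F8 | step 1 | 1-butylcyclohexan-1-ol | CCCCC1(O)CCCCC1
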